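## The problem

Target 24 is a flavan: ring A is the benzo ring of the chroman, ring C the pyran (O1, C2, C3, C4), and ring B the 5-hydroxy-2-methoxyphenyl group on C2. C6 carries a 1,3-diarylpropyl chain whose methine Ca bears ring D (4-hydroxyphenyl) and whose methylenes Cb and Cc lead to ring E (4-hydroxy-2-methoxyphenyl). Only ring C has to be closed; the rest is the joining of four arenes through sp3 carbons. The two stereocentres, Ca (R) and C2 (S), lie on opposite edges of ring A, six bonds apart, so neither can direct the other. Each needs its own reagent control and high enantiopurity, because the remote diastereomers would be very hard to separate. Ring A is a resorcinol whose oxygens end differently (O1 inside ring C, the C7 hydroxyl free), so they must be told apart early. The fragile points are the C2–O1 bond (a benzylic ether beside an ortho-methoxyaryl ring, labile to acid and hydrogenolysis), the doubly benzylic Ca–H ortho and para to the ring A oxygens, and four oxidisable phenols that must be unveiled last without loss of the two methyl ethers. The opening feature is that C2 is a benzylic carbinol carbon tied to ring A only through C3 and C4: C2–C3 is the bond between a ring B aldehyde carbon and the terminus of an ethynyl group on C4a, and O1–C2 is the bond formed when the C8a phenol displaces the activated carbinol.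

## Retrosynthesis

**24 from 23 (four O–benzyl bonds).** The phenols are carried as benzyl ethers because the two methyl ethers must stay and the unmasking must be neutral. The forward step is hydrogenolysis of 23, which must leave the C2–O1 bond intact.

**23 from 22, 21 and 20 (O1–C2).** Ring C is opened at O1–C2 rather than O1–C8a. The alternative cut would need an aryl C–O coupling on a hindered, electron-rich arene, and an acid-mediated closure would lose control of C2. Phenol 22 carries the (R)-carbinol, and Mitsunobu closure inverts it to (2S). Phenol 22 comes from silyl ether 21 by fluoride, and 21 from propargylic alcohol 20 by saturation of the triple bond. The forward steps must give a clean SN2 reaction at an electron-rich benzylic carbinol and must reduce an alkyne without touching four benzyl ethers.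

**20 from 15 and 18 (C2–C3, the key cut).** Cutting C3–C4 or C4–C4a would give sp3 couplings with no handle on C2. Cutting C2–C3 creates the stereocentre in the bond-forming event and splits the molecule into alkyne 15 and the trivial aldehyde 18. The precursor is simpler by ring B and one stereocentre. The forward reaction must select one face of an ortho-methoxybenzaldehyde under catalyst control and must tolerate silyl and benzyl ethers.

**15 from 14 and 13 (C4a–C(sp)).** The ethynyl group comes from aryl iodide 13 by Sonogashira coupling with a silyl-capped acetylene to give 14, followed by C-desilylation. The C8a oxygen must already be silylated so that no benzofuran can form.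

**13 from 11, and 11 from 7 and 9 (Cc–ring E).** Ring E is attached at the ketone oxidation level: aryl Grignard reagent 10, from bromide 9, adds once to Weinreb amide 7 to give ketone 11. The carbonyl oxygen is then removed through carbinol 12 by ionic hydrogenation. This is the only acid-demanding operation and it is placed here, before the alkyne and ring C exist.

**7 from 6 and 5 (C4a–I and C7–O–benzyl).** In 5 the only free phenol is the C7 hydroxyl, and C4a is para to it. Iodination at this stage is therefore regioselective, and chemoselective too, because the equally electron-rich ring E is not yet in the molecule. Benzylation of 6 then gives 7.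

**5 from 4 (lactone C–O).** Opening lactone 4 to the Weinreb amide frees the C7 hydroxyl and turns Cc into an acyl group that accepts exactly one aryl nucleophile.

**4 from 2 and 3, and 2 from 1 (Ca–ring D).** Ca is set by rhodium-catalysed conjugate addition of boronic acid 3 to coumarin 2. In umbelliferone 1 the lactone already ties up the future C7 oxygen, so silylation of its one free hydroxyl marks the future O1 and differentiates the resorcinol in the first step.

**Fragments.** Aldehyde 18 comes from 16 by selective benzylation to 17 and methylation. Bromide 9 comes from phenol 8 by benzylation.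

## Roads not taken

**Alternative 1:** The cut is Ca–Cb, with a temporary O7–Cc bond. A chiral phosphoric acid would dehydrate flavan carbinol A1 (either Ca epimer) to an ortho-quinone methide, and enamide A2 would add at Ca. The C7 oxygen would then close onto Cc with loss of acetamide, giving chromene A3.
- Merits: the step is stereoconvergent, Ca is set late by the catalyst, and ring E with both chain carbons arrives in one convergent operation.
- Weak points: A3 holds an O7–Cc bond and a Cb=Cc enol ether that the target lacks. Removing them means either acid hydrolysis and deoxygenation beside the acid-labile C2–O1 ether, or hydrogenolysis of one 2-arylchroman C–O bond in the presence of a second, nearly identical one. The Brønsted acid that forms the quinone methide can also ionise C2–O1. C2 still has to be set separately to make A1.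
- Comparison: Alternative 1 is more convergent and needs no early chiral rhodium step. The chosen plan is longer and linear, but it never has to excise an extra bond and applies no acid once ring C exists.

**Alternative 2:** The cut is Ca–ring D, made late. Rhodium–bisphosphine catalysis would add boronic acid 3 to the flavan-fused coumarin A4, giving lactone A5 with Ca set.
- Merits: it is the same well-proven conjugate addition used here, and it is tested on the real system. The lactone protects the C7 oxygen, so ring A needs no silyl/benzyl differentiation; in protecting-group economy this road is better.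
- Weak points: A4 needs an enantiopure flavan and a pyranone annulation first, and its coumarin carries an extra donor, which lowers reactivity at Ca. After A5, ring E must be added to Cc and the carbonyl oxygen removed while the C2–O1 ether is present; the ionic deoxygenation that the chosen plan runs before ring C exists would then threaten ring C.
- Comparison: the stereo-setting steps are equally reliable. The chosen plan gives up some protecting-group economy to have the acid step before the flavan is formed and a neutral endgame.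

**Alternative 3:** The cut is O1–C8a. Phenol A6 would be oxidised (PhI(OAc)2, methanol) to the 4-methoxycyclohexadienone A7. The tethered (S)-hydroxyl would add to C8a and methanol would be lost, closing ring C and giving A8.
- Merits: the carbinol C–O bond is never broken, so C2 is carried with retention and cannot leak through ionisation; this is a real advantage over the Mitsunobu closure. Ring A needs no oxygen at C8a beforehand, which saves the silyl operations.
- Weak points: one phenol must be oxidised beside three other electron-rich arenes, including a hydroquinone-type ring B. The doubly benzylic Ca–H next to that phenol may be lost through a quinone methide, which would erase Ca. C5 and C8a are both enone β-carbons within reach of the hydroxyl, so regiochemistry depends only on the bulk at C6.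
- Comparison: Alternative 3 is shorter on paper and safer at C2. The chosen plan accepts the ionisation risk in the Mitsunobu step (covered by a fallback) in exchange for operations whose chemoselectivity is predictable.

Key step: step 13

Assumption: (R,R)-ProPhenol is written on the understanding that it delivers the alkynyl group to the Re face of aldehyde 18, which gives the (1R)-carbinol. If the sense is the reverse, (S,S)-ProPhenol takes its place and nothing else changes.

## Route

Step 1
Reactants: 1 umbelliferone (7-hydroxycoumarin)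
Product: 2 7-[(triisopropylsilyl)oxy]-2H-chromen-2-one
Conditions: TIPSCl, imidazole, DMF, rt
Reagents that add atoms: triisopropylsilyl chloride, CC(C)[Si](Cl)(C(C)C)C(C)C
Why: Phenol silylation with a silyl chloride and imidazole; the bulky triisopropylsilyl ether should survive the aqueous, basic, organometallic and acidic steps that follow and marks this oxygen as the future O1.

Step 2
Reactants: 2 7-[(triisopropylsilyl)oxy]-2H-chromen-2-one; 3 4-(benzyloxy)phenylboronic acid
Product: 4 (4R)-4-[4-(benzyloxy)phenyl]-7-[(triisopropylsilyl)oxy]chroman-2-one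
Conditions: Rh(acac)(C2H4)2 (3 mol%), (R)-Segphos (3.3 mol%), 3 (excess), dioxane/H2O 10:1, 60 °C
Reagents that add atoms: none
Why: Rhodium-catalysed asymmetric 1,4-addition of an arylboronic acid to a coumarin (Hayashi–Miyaura reaction); the aryl–rhodium–(R)-Segphos species adds to one face of C3=C4 and water protonates the rhodium enolate, which on simple coumarins gives (4R)-4-arylchroman-2-ones in very high ee. The neutral medium should leave the silyl and benzyl ethers alone.

Step 3
Reactants: 4 (4R)-4-[4-(benzyloxy)phenyl]-7-[(triisopropylsilyl)oxy]chroman-2-one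
Product: 5 (3R)-3-[4-(benzyloxy)phenyl]-3-{2-hydroxy-4-[(triisopropylsilyl)oxy]phenyl}-N-methoxy-N-methylpropanamide
Conditions: MeNH(OMe)·HCl, Al(CH3)3, CH2Cl2, 0 °C → rt
Reagents that add atoms: N,O-dimethylhydroxylamine hydrochloride, CNOC.Cl
Why: Weinreb aminolysis of an aryl ester by the aluminium amide formed in the flask; it frees the C7 phenol and makes Cc an acyl group that takes up only one carbanion. Ca is not enolisable and should stay (R).

Step 4
Reactants: 5 (3R)-3-[4-(benzyloxy)phenyl]-3-{2-hydroxy-4-[(triisopropylsilyl)oxy]phenyl}-N-methoxy-N-methylpropanamide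
Product: 6 (3R)-3-[4-(benzyloxy)phenyl]-3-{2-hydroxy-5-iodo-4-[(triisopropylsilyl)oxy]phenyl}-N-methoxy-N-methylpropanamide
Conditions: NIS (1.05 equiv), MeCN, 0 °C, dark
Reagents that add atoms: N-iodosuccinimide, O=C1CCC(=O)N1I
Why: Electrophilic aromatic iodination of a phenol; the only free phenol directs to its para position (the future C4a), the site between the two oxygens is shielded by the silyl group, and ring D as a mono-ether is far less reactive.

Step 5
Reactants: 6 (3R)-3-[4-(benzyloxy)phenyl]-3-{2-hydroxy-5-iodo-4-[(triisopropylsilyl)oxy]phenyl}-N-methoxy-N-methylpropanamide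
Product: 7 (3R)-3-{2-(benzyloxy)-5-iodo-4-[(triisopropylsilyl)oxy]phenyl}-3-[4-(benzyloxy)phenyl]-N-methoxy-N-methylpropanamide
Conditions: BnBr, K2CO3, acetone, 50 °C
Reagents that add atoms: benzyl bromide, BrCc1ccccc1
Why: Williamson benzylation of the phenoxide; benzyl matches the other phenol protecting groups so that all fall together at the end, and dry carbonate in acetone should not cleave the hindered aryl silyl ether.

Step 6
Reactants: 8 4-bromo-3-methoxyphenol
Product: 9 4-(benzyloxy)-1-bromo-2-methoxybenzene
Conditions: BnBr, K2CO3, DMF, rt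
Reagents that add atoms: benzyl bromide, BrCc1ccccc1
Why: Williamson ether synthesis on a simple phenol.

Step 7
Reactants: 9 4-(benzyloxy)-1-bromo-2-methoxybenzene; 7 (3R)-3-{2-(benzyloxy)-5-iodo-4-[(triisopropylsilyl)oxy]phenyl}-3-[4-(benzyloxy)phenyl]-N-methoxy-N-methylpropanamide
Product: 11 (3R)-3-{2-(benzyloxy)-5-iodo-4-[(triisopropylsilyl)oxy]phenyl}-1-[4-(benzyloxy)-2-methoxyphenyl]-3-[4-(benzyloxy)phenyl]propan-1-one, via aryl Grignard reagent 10 (not isolated)
Conditions: 9, Mg, THF, reflux; solution decanted from Mg onto 7, THF, 0 °C → rt; aq. NH4Cl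
Reagents that add atoms: none
Why: Grignard formation and acyl substitution on a Weinreb amide; the chelated tetrahedral magnesium adduct holds until work-up, so only one aryl group adds. An aryl Grignard reagent at 0 °C should not undergo halogen–metal exchange with the electron-rich aryl iodide, as an aryllithium would.

Step 8
Reactants: 11 (3R)-3-{2-(benzyloxy)-5-iodo-4-[(triisopropylsilyl)oxy]phenyl}-1-[4-(benzyloxy)-2-methoxyphenyl]-3-[4-(benzyloxy)phenyl]propan-1-one
Product: 13 {5-(benzyloxy)-4-[(1R)-3-[4-(benzyloxy)-2-methoxyphenyl]-1-[4-(benzyloxy)phenyl]propyl]-2-iodophenoxy}triisopropylsilane, via benzylic alcohol 12 (not isolated)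
Conditions: NaBH4, THF/MeOH, 0 °C → rt; solvent exchange; Et3SiH (3 equiv), CF3CO2H (5 equiv), CH2Cl2, −20 → 0 °C
Reagents that add atoms: none
Why: Borohydride reduction followed by ionic hydrogenation (Kursanov–Parnes type): the carbinol on the 2,4-dialkoxyphenyl ring E ionises in dilute acid at low temperature and Et3SiH captures the cation. The nearest positions for Friedel–Crafts closure are meta to oxygen, so hydride capture should win and Ca should stay (R). Brief cold acid should spare the aryl iodide and the benzyl and silyl ethers.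

Step 9
Reactants: 13 {5-(benzyloxy)-4-[(1R)-3-[4-(benzyloxy)-2-methoxyphenyl]-1-[4-(benzyloxy)phenyl]propyl]-2-iodophenoxy}triisopropylsilane
Product: 14 {5-(benzyloxy)-4-[(1R)-3-[4-(benzyloxy)-2-methoxyphenyl]-1-[4-(benzyloxy)phenyl]propyl]-2-[(trimethylsilyl)ethynyl]phenoxy}triisopropylsilane
Conditions: HC≡CSiMe3, PdCl2(PPh3)2 (5 mol%), CuI (10 mol%), Et3N, THF, 50 °C
Reagents that add atoms: trimethylsilylacetylene, C#C[Si](C)(C)C
Why: Sonogashira coupling of an aryl iodide (zerovalent palladium with a monovalent copper acetylide); the silylated phenol cannot close to a benzofuran and the trimethylsilyl cap prevents double coupling.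

Step 10
Reactants: 14 {5-(benzyloxy)-4-[(1R)-3-[4-(benzyloxy)-2-methoxyphenyl]-1-[4-(benzyloxy)phenyl]propyl]-2-[(trimethylsilyl)ethynyl]phenoxy}triisopropylsilane
Product: 15 {5-(benzyloxy)-4-[(1R)-3-[4-(benzyloxy)-2-methoxyphenyl]-1-[4-(benzyloxy)phenyl]propyl]-2-ethynylphenoxy}triisopropylsilane
Conditions: K2CO3 (0.2 equiv), MeOH/THF, 0 °C
Reagents that add atoms: none
Why: Methanolysis of the C(sp)–Si bond by catalytic methoxide; the hindered aryl triisopropylsilyl ether is cleaved much more slowly, so the phenol should stay masked at 0 °C.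

Step 11
Reactants: 16 2,5-dihydroxybenzaldehyde
Product: 17 5-(benzyloxy)-2-hydroxybenzaldehyde
Conditions: BnBr (1.0 equiv), K2CO3 (1.0 equiv), acetone, rt → 50 °C
Reagents that add atoms: benzyl bromide, BrCc1ccccc1
Why: Williamson benzylation; the C2 hydroxyl is hydrogen-bonded to the aldehyde and less nucleophilic, so one equivalent of benzyl bromide should go to the C5 hydroxyl.

Step 12
Reactants: 17 5-(benzyloxy)-2-hydroxybenzaldehyde
Product: 18 5-(benzyloxy)-2-methoxybenzaldehyde
Conditions: MeI, K2CO3, DMF, rt
Reagents that add atoms: iodomethane, CI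
Why: Williamson O-methylation of the remaining phenol.

Step 13
Reactants: 15 {5-(benzyloxy)-4-[(1R)-3-[4-(benzyloxy)-2-methoxyphenyl]-1-[4-(benzyloxy)phenyl]propyl]-2-ethynylphenoxy}triisopropylsilane; 18 5-(benzyloxy)-2-methoxybenzaldehyde
Product: 20 (1R)-1-[5-(benzyloxy)-2-methoxyphenyl]-3-{4-(benzyloxy)-5-[(1R)-3-[4-(benzyloxy)-2-methoxyphenyl]-1-[4-(benzyloxy)phenyl]propyl]-2-[(triisopropylsilyl)oxy]phenyl}prop-2-yn-1-ol, via alkynyl(methyl)zinc 19 (not isolated)
Conditions: Zn(CH3)2 (2 equiv), (R,R)-ProPhenol (20 mol%), Ph3P=O (40 mol%), toluene, 0 °C → rt; then 18 (1.5 equiv), 4 °C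
Reagents that add atoms: none
Why: Zinc–ProPhenol alkynylation of an aryl aldehyde. Zn(CH3)2 and the ligand form a dinuclear zinc alkoxide that deprotonates 15 with loss of methane and gives alkynyl(methyl)zinc 19; in the dinuclear complex one zinc binds the carbonyl oxygen of 18 and the other holds the alkynyl group, which is transferred to a single carbonyl face, and Ph3P=O speeds turnover. The closest known reaction is the same catalyst adding arylacetylenes to aryl and unsaturated aldehydes. No ring closes. The new stereocentre, the future C2 formed as (1R), is controlled only by the ligand enantiomer, since Ca lies six bonds away across ring A and the rigid alkyne. The step needs alkynyl transfer to outrun methyl transfer, which the much higher transfer rate of sp carbon from zinc should secure, and it needs the ligand rather than the ortho-methoxy group to organise the aldehyde. The silyl and benzyl ethers are inert to organozinc reagents, and an excess of the cheap aldehyde makes the valuable alkyne the limiting partner.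

Step 14
Reactants: 20 (1R)-propargylic alcohol from step 13
Product: 21 (1R)-1-[5-(benzyloxy)-2-methoxyphenyl]-3-{4-(benzyloxy)-5-[(1R)-3-[4-(benzyloxy)-2-methoxyphenyl]-1-[4-(benzyloxy)phenyl]propyl]-2-[(triisopropylsilyl)oxy]phenyl}propan-1-ol
Conditions: H2 (1 atm), 10% Pd/C, Ph2S (0.1 equiv), EtOAc, rt
Reagents that add atoms: none
Why: Heterogeneous hydrogenation over sulfide-poisoned Pd/C; the catalyst still saturates C≡C bonds but is too deactivated for hydrogenolysis of aryl benzyl ethers or of the benzylic C–OH bond, so the carbinol centre should be untouched.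

Step 15
Reactants: 21 (1R)-silyl ether carbinol from step 14
Product: 22 5-(benzyloxy)-4-[(1R)-3-[4-(benzyloxy)-2-methoxyphenyl]-1-[4-(benzyloxy)phenyl]propyl]-2-{(3R)-3-[5-(benzyloxy)-2-methoxyphenyl]-3-hydroxypropyl}phenol
Conditions: Bu4NF, THF, 0 °C
Reagents that add atoms: none
Why: Fluoride cleavage of an aryl silyl ether; benzyl and methyl ethers and the secondary alcohol are inert, and with the alkyne gone the free phenol cannot cyclise to a benzofuran.

Step 16
Reactants: 22 phenol carbinol from step 15
Product: 23 (2S)-7-(benzyloxy)-2-[5-(benzyloxy)-2-methoxyphenyl]-6-[(1R)-3-[4-(benzyloxy)-2-methoxyphenyl]-1-[4-(benzyloxy)phenyl]propyl]chroman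
Conditions: PPh3, DIAD, THF, 0 °C → rt, high dilution
Reagents that add atoms: none
Why: Intramolecular Mitsunobu etherification; the alcohol is activated as an oxyphosphonium ion and displaced by the C8a phenoxide in a 6-exo-tet SN2 closure with inversion, which turns the (R)-carbinol into (2S). The phenol is an ideal pronucleophile, and low temperature in THF disfavours ionisation.

Step 17
Reactants: 23 tetrabenzyl (2S)-flavan from step 16
Product: 24 (2S)-2-(5-hydroxy-2-methoxyphenyl)-6-[(1R)-3-(4-hydroxy-2-methoxyphenyl)-1-(4-hydroxyphenyl)propyl]chroman-7-ol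
Conditions: H2 (1 atm), 10% Pd/C, EtOAc/MeOH, rt, no acid
Reagents that add atoms: none
Why: Catalytic hydrogenolysis of four aryl benzyl ethers under neutral conditions; methyl ethers are inert, and the secondary C2–O1 ether held in ring C should be cleaved far more slowly than the O-benzyl groups if no acid is present and the reaction is stopped after four equivalents of H2.

## Compound list

1 | umbelliferone (7-hydroxy-2H-chromen-2-one) | O=c1ccc2ccc(O)cc2o1 | starting material
2 | 7-[(triisopropylsilyl)oxy]-2H-chromen-2-one | O=c1ccc2ccc(O[Si](C(C)C)(C(C)C)C(C)C)cc2o1 | intermediate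
3 | 4-(benzyloxy)phenylboronic acid | OB(O)c1ccc(OCc2ccccc2)cc1 | starting material
4 | (4R)-4-[4-(benzyloxy)phenyl]-7-[(triisopropylsilyl)oxy]chroman-2-one | O=C1C[C@H](c2ccc(OCc3ccccc3)cc2)c2ccc(O[Si](C(C)C)(C(C)C)C(C)C)cc2O1 | intermediate
5 | (3R)-3-[4-(benzyloxy)phenyl]-3-{2-hydroxy-4-[(triisopropylsilyl)oxy]phenyl}-N-methoxy-N-methylpropanamide | CON(C)C(=O)C[C@H](c1ccc(OCc2ccccc2)cc1)c1ccc(O[Si](C(C)C)(C(C)C)C(C)C)cc1O | intermediate
6 | (3R)-3-[4-(benzyloxy)phenyl]-3-{2-hydroxy-5-iodo-4-[(triisopropylsilyl)oxy]phenyl}-N-methoxy-N-methylpropanamide | CON(C)C(=O)C[C@H](c1ccc(OCc2ccccc2)cc1)c1cc(I)c(O[Si](C(C)C)(C(C)C)C(C)C)cc1O | intermediate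
7 | (3R)-3-{2-(benzyloxy)-5-iodo-4-[(triisopropylsilyl)oxy]phenyl}-3-[4-(benzyloxy)phenyl]-N-methoxy-N-methylpropanamide | CON(C)C(=O)C[C@H](c1ccc(OCc2ccccc2)cc1)c1cc(I)c(O[Si](C(C)C)(C(C)C)C(C)C)cc1OCc1ccccc1 | intermediate
8 | 4-bromo-3-methoxyphenol | COc1cc(O)ccc1Br | starting material
9 | 4-(benzyloxy)-1-bromo-2-methoxybenzene | COc1cc(OCc2ccccc2)ccc1Br | intermediate
10 | [4-(benzyloxy)-2-methoxyphenyl]magnesium bromide (not isolated) | COc1cc(OCc2ccccc2)ccc1[Mg]Br | intermediate
11 | (3R)-3-{2-(benzyloxy)-5-iodo-4-[(triisopropylsilyl)oxy]phenyl}-1-[4-(benzyloxy)-2-methoxyphenyl]-3-[4-(benzyloxy)phenyl]propan-1-one | COc1cc(OCc2ccccc2)ccc1C(=O)C[C@H](c1ccc(OCc2ccccc2)cc1)c1cc(I)c(O[Si](C(C)C)(C(C)C)C(C)C)cc1OCc1ccccc1 | intermediate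
12 | (1RS,3R)-3-{2-(benzyloxy)-5-iodo-4-[(triisopropylsilyl)oxy]phenyl}-1-[4-(benzyloxy)-2-methoxyphenyl]-3-[4-(benzyloxy)phenyl]propan-1-ol, both C1 epimers (not isolated) | COc1cc(OCc2ccccc2)ccc1C(O)C[C@H](c1ccc(OCc2ccccc2)cc1)c1cc(I)c(O[Si](C(C)C)(C(C)C)C(C)C)cc1OCc1ccccc1 | intermediate
13 | {5-(benzyloxy)-4-[(1R)-3-[4-(benzyloxy)-2-methoxyphenyl]-1-[4-(benzyloxy)phenyl]propyl]-2-iodophenoxy}triisopropylsilane | COc1cc(OCc2ccccc2)ccc1CC[C@H](c1ccc(OCc2ccccc2)cc1)c1cc(I)c(O[Si](C(C)C)(C(C)C)C(C)C)cc1OCc1ccccc1 | intermediate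
14 | {5-(benzyloxy)-4-[(1R)-3-[4-(benzyloxy)-2-methoxyphenyl]-1-[4-(benzyloxy)phenyl]propyl]-2-[(trimethylsilyl)ethynyl]phenoxy}triisopropylsilane | COc1cc(OCc2ccccc2)ccc1CC[C@H](c1ccc(OCc2ccccc2)cc1)c1cc(C#C[Si](C)(C)C)c(O[Si](C(C)C)(C(C)C)C(C)C)cc1OCc1ccccc1 | intermediate
15 | {5-(benzyloxy)-4-[(1R)-3-[4-(benzyloxy)-2-methoxyphenyl]-1-[4-(benzyloxy)phenyl]propyl]-2-ethynylphenoxy}triisopropylsilane | COc1cc(OCc2ccccc2)ccc1CC[C@H](c1ccc(OCc2ccccc2)cc1)c1cc(C#C)c(O[Si](C(C)C)(C(C)C)C(C)C)cc1OCc1ccccc1 | intermediate
16 | 2,5-dihydroxybenzaldehyde | O=Cc1cc(O)ccc1O | starting material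
17 | 5-(benzyloxy)-2-hydroxybenzaldehyde | O=Cc1cc(OCc2ccccc2)ccc1O | intermediate
18 | 5-(benzyloxy)-2-methoxybenzaldehyde | COc1ccc(OCc2ccccc2)cc1C=O | intermediate
19 | ({4-(benzyloxy)-5-[(1R)-3-[4-(benzyloxy)-2-methoxyphenyl]-1-[4-(benzyloxy)phenyl]propyl]-2-[(triisopropylsilyl)oxy]phenyl}ethynyl)(methyl)zinc (not isolated) | COc1cc(OCc2ccccc2)ccc1CC[C@H](c1ccc(OCc2ccccc2)cc1)c1cc(C#C[Zn]C)c(O[Si](C(C)C)(C(C)C)C(C)C)cc1OCc1ccccc1 | intermediate
20 | (1R)-1-[5-(benzyloxy)-2-methoxyphenyl]-3-{4-(benzyloxy)-5-[(1R)-3-[4-(benzyloxy)-2-methoxyphenyl]-1-[4-(benzyloxy)phenyl]propyl]-2-[(triisopropylsilyl)oxy]phenyl}prop-2-yn-1-ol | COc1cc(OCc2ccccc2)ccc1CC[C@H](c1ccc(OCc2ccccc2)cc1)c1cc(C#C[C@@H](O)c2cc(OCc3ccccc3)ccc2OC)c(O[Si](C(C)C)(C(C)C)C(C)C)cc1OCc1ccccc1 | intermediate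
21 | (1R)-1-[5-(benzyloxy)-2-methoxyphenyl]-3-{4-(benzyloxy)-5-[(1R)-3-[4-(benzyloxy)-2-methoxyphenyl]-1-[4-(benzyloxy)phenyl]propyl]-2-[(triisopropylsilyl)oxy]phenyl}propan-1-ol | COc1cc(OCc2ccccc2)ccc1CC[C@H](c1ccc(OCc2ccccc2)cc1)c1cc(CC[C@@H](O)c2cc(OCc3ccccc3)ccc2OC)c(O[Si](C(C)C)(C(C)C)C(C)C)cc1OCc1ccccc1 | intermediate
22 | 5-(benzyloxy)-4-[(1R)-3-[4-(benzyloxy)-2-methoxyphenyl]-1-[4-(benzyloxy)phenyl]propyl]-2-{(3R)-3-[5-(benzyloxy)-2-methoxyphenyl]-3-hydroxypropyl}phenol | COc1cc(OCc2ccccc2)ccc1CC[C@H](c1ccc(OCc2ccccc2)cc1)c1cc(CC[C@@H](O)c2cc(OCc3ccccc3)ccc2OC)c(O)cc1OCc1ccccc1 | intermediate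
23 | (2S)-7-(benzyloxy)-2-[5-(benzyloxy)-2-methoxyphenyl]-6-[(1R)-3-[4-(benzyloxy)-2-methoxyphenyl]-1-[4-(benzyloxy)phenyl]propyl]chroman | COc1cc(OCc2ccccc2)ccc1CC[C@H](c1ccc(OCc2ccccc2)cc1)c1cc2c(cc1OCc1ccccc1)O[C@H](c1cc(OCc3ccccc3)ccc1OC)CC2 | intermediate
24 | (2S)-2-(5-hydroxy-2-methoxyphenyl)-6-[(1R)-3-(4-hydroxy-2-methoxyphenyl)-1-(4-hydroxyphenyl)propyl]chroman-7-ol | COc1cc(O)ccc1CC[C@H](c1ccc(O)cc1)c1cc2c(cc1O)O[C@H](c1cc(O)ccc1OC)CC2 | target

## Step count and least certain steps

Total step count: 17. Longest linear sequence: 14 steps from umbelliferone 1 (steps 1–5, 7–10, 13–17). Steps 6, 11 and 12 prepare the ring E and ring B fragments.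

**Step 13 (key step).** The most likely failures are incomplete consumption of the bulky, limiting alkyne and lowered face selectivity. The ortho-methoxy group of 18 can bind zinc and compete with the ligand for organising the carbonyl, and slow alkynyl transfer would let methyl transfer consume aldehyde. The fallback keeps the acetylide-plus-aldehyde bond formation but moves stereocontrol to a ketone reduction. It sets out from 15 and 18 and returns at 21.
- Alkyne 15 is deprotonated with n-BuLi (THF, −78 °C) and added to 18, giving 1-[5-(benzyloxy)-2-methoxyphenyl]-3-{4-(benzyloxy)-5-[(1R)-3-[4-(benzyloxy)-2-methoxyphenyl]-1-[4-(benzyloxy)phenyl]propyl]-2-[(triisopropylsilyl)oxy]phenyl}prop-2-yn-1-ol as both carbinol epimers F1.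
- MnO2 in CH2Cl2 should oxidise it to the corresponding prop-2-yn-1-one F2.
- Hydrogenation over Pd/C with Ph2S should give the saturated aryl ketone, the corresponding propan-1-one F3.
- Corey–Bakshi–Shibata reduction of F3 with (S)-2-methyl-CBS-oxazaborolidine and BH3·SMe2 should give the (1R)-carbinol 21; aryl alkyl ketones are the best substrates for this reduction.

**Step 2.** The 7-silyloxy group donates into the enoate and lowers electrophilicity at C4. Conjugate addition may then be slower than protodeboronation of 3, and prolonged heating in aqueous dioxane may cost the silyl ether. The fallback sets Ca by hydride delivery instead of aryl delivery. It sets out from 2 and 3 and returns at 4.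
- Oxidative Heck arylation (Pd(OAc)2, 1,10-phenanthroline, O2, DMF) should give 4-[4-(benzyloxy)phenyl]-7-[(triisopropylsilyl)oxy]-2H-chromen-2-one F4.
- Copper hydride conjugate reduction (Cu(OAc)2, the DTBM-Segphos enantiomer that gives the (4R) product, diethoxymethylsilane, t-BuOH, toluene) should then give 4.

**Step 14.** Possible failures are loss of benzyl groups, hydrogenolysis of the propargylic or benzylic C–O bond, palladium hydride isomerisation of the intermediate allylic alcohol to the ketone (which would erase the new stereocentre), or stalling at the alkene beside the bulky silyl ether. The fallback sets out from 20 and returns at 21. It uses diimide generated from 2-nitrobenzenesulfonyl hydrazide and Et3N in CH2Cl2 at rt, in excess. This is a metal-free, concerted syn transfer of H2 that can neither cleave C–O bonds nor move double bonds. It makes no new compound (F0).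

**Step 16.** The activated carbinol sits on an ortho-methoxyaryl ring. Partial ionisation of the oxyphosphonium ion would erode configuration at C2, and elimination to the styrene is the other leak. The fallback sets C2 by asymmetric hydrogenation instead of substitution. It sets out from 22 and returns at 23.
- MnO2 should oxidise the benzylic alcohol to 1-[5-(benzyloxy)-2-methoxyphenyl]-3-{4-(benzyloxy)-5-[(1R)-3-[4-(benzyloxy)-2-methoxyphenyl]-1-[4-(benzyloxy)phenyl]propyl]-2-hydroxyphenyl}propan-1-one F5.
- Catalytic TsOH in toluene with removal of water should cyclodehydrate it to 7-(benzyloxy)-2-[5-(benzyloxy)-2-methoxyphenyl]-6-[(1R)-3-[4-(benzyloxy)-2-methoxyphenyl]-1-[4-(benzyloxy)phenyl]propyl]-4H-chromene F6.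
- Hydrogenation with [Ir(cod)(tBu-PHOX)]BArF, using the ligand enantiomer that gives (2S), should deliver 23 with the benzyl ethers intact.

**Step 17.** Possible failures are hydrogenolytic opening of ring C at the benzylic C2–O1 bond and slow removal of the hindered C7 benzyl group, which would prolong exposure. The fallback replaces hydrogenolysis by Lewis-acid debenzylation. It sets out from 23 and returns at 24, using BCl3 with pentamethylbenzene as cation scavenger in CH2Cl2 at −78 °C; aryl methyl ethers survive at this temperature. It makes no new compound (F0).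

## Further compounds

F1 | step 13 | 1-[5-(benzyloxy)-2-methoxyphenyl]-3-{4-(benzyloxy)-5-[(1R)-3-[4-(benzyloxy)-2-methoxyphenyl]-1-[4-(benzyloxy)phenyl]propyl]-2-[(triisopropylsilyl)oxy]phenyl}prop-2-yn-1-ol, both C1 epimers | COc1cc(OCc2ccccc2)ccc1CC[C@H](c1ccc(OCc2ccccc2)cc1)c1cc(C#CC(O)c2cc(OCc3ccccc3)ccc2OC)c(O[Si](C(C)C)(C(C)C)C(C)C)cc1OCc1ccccc1
F2 | step 13 | 1-[5-(benzyloxy)-2-methoxyphenyl]-3-{4-(benzyloxy)-5-[(1R)-3-[4-(benzyloxy)-2-methoxyphenyl]-1-[4-(benzyloxy)phenyl]propyl]-2-[(triisopropylsilyl)oxy]phenyl}prop-2-yn-1-one | COc1cc(OCc2ccccc2)ccc1CC[C@H](c1ccc(OCc2ccccc2)cc1)c1cc(C#CC(=O)c2cc(OCc3ccccc3)ccc2OC)c(O[Si](C(C)C)(C(C)C)C(C)C)cc1OCc1ccccc1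
F3 | step 13 | 1-[5-(benzyloxy)-2-methoxyphenyl]-3-{4-(benzyloxy)-5-[(1R)-3-[4-(benzyloxy)-2-methoxyphenyl]-1-[4-(benzyloxy)phenyl]propyl]-2-[(triisopropylsilyl)oxy]phenyl}propan-1-one | COc1cc(OCc2ccccc2)ccc1CC[C@H](c1ccc(OCc2ccccc2)cc1)c1cc(CCC(=O)c2cc(OCc3ccccc3)ccc2OC)c(O[Si](C(C)C)(C(C)C)C(C)C)cc1OCc1ccccc1
F4 | step 2 | 4-[4-(benzyloxy)phenyl]-7-[(triisopropylsilyl)oxy]-2H-chromen-2-one | O=c1cc(-c2ccc(OCc3ccccc3)cc2)c2ccc(O[Si](C(C)C)(C(C)C)C(C)C)cc2o1
F0 | step 14 | none | none
F5 | step 16 | 1-[5-(benzyloxy)-2-methoxyphenyl]-3-{4-(benzyloxy)-5-[(1R)-3-[4-(benzyloxy)-2-methoxyphenyl]-1-[4-(benzyloxy)phenyl]propyl]-2-hydroxyphenyl}propan-1-one | COc1cc(OCc2ccccc2)ccc1CC[C@H](c1ccc(OCc2ccccc2)cc1)c1cc(CCC(=O)c2cc(OCc3ccccc3)ccc2OC)c(O)cc1OCc1ccccc1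
F6 | step 16 | 7-(benzyloxy)-2-[5-(benzyloxy)-2-methoxyphenyl]-6-[(1R)-3-[4-(benzyloxy)-2-methoxyphenyl]-1-[4-(benzyloxy)phenyl]propyl]-4H-chromene | COc1cc(OCc2ccccc2)ccc1CC[C@H](c1ccc(OCc2ccccc2)cc1)c1cc2c(cc1OCc1ccccc1)OC(c1cc(OCc3ccccc3)ccc1OC)=CC2
F0 | step 17 | none | none
A1 | alternative 1 | (2S)-2-[5-(benzyloxy)-2-methoxyphenyl]-6-{[4-(benzyloxy)phenyl](hydroxy)methyl}chroman-7-ol, both Ca epimers | OC(c1ccc(OCc2ccccc2)cc1)c1cc2c(cc1O)O[C@H](c1cc(OCc3ccccc3)ccc1OC)CC2
A2 | alternative 1 | N-{1-[4-(benzyloxy)-2-methoxyphenyl]ethenyl}acetamide | C=C(NC(C)=O)c1ccc(OCc2ccccc2)cc1OC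
A3 | alternative 1 | (4R,8S)-2-[4-(benzyloxy)-2-methoxyphenyl]-4-[4-(benzyloxy)phenyl]-8-[5-(benzyloxy)-2-methoxyphenyl]-7,8-dihydro-4H,6H-pyrano[3,2-g]chromene | COc1cc(OCc2ccccc2)ccc1C1=C[C@H](c2ccc(OCc4ccccc4)cc2)c2cc3c(cc2O1)O[C@H](c2cc(OCc4ccccc4)ccc2OC)CC3
A4 | alternative 2 | (8S)-8-[5-(benzyloxy)-2-methoxyphenyl]-7,8-dihydro-2H,6H-pyrano[3,2-g]chromen-2-one | O=C1C=Cc2cc3c(cc2O1)O[C@H](c2cc(OCc4ccccc4)ccc2OC)CC3
A5 | alternative 2 | (4R,8S)-4-[4-(benzyloxy)phenyl]-8-[5-(benzyloxy)-2-methoxyphenyl]-3,4,7,8-tetrahydro-2H,6H-pyrano[3,2-g]chromen-2-one | O=C1C[C@H](c2ccc(OCc4ccccc4)cc2)c2cc3c(cc2O1)O[C@H](c2cc(OCc4ccccc4)ccc2OC)CC3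
A6 | alternative 3 | 2-[(1R)-3-[4-(benzyloxy)-2-methoxyphenyl]-1-[4-(benzyloxy)phenyl]propyl]-4-{(3S)-3-[5-(benzyloxy)-2-methoxyphenyl]-3-hydroxypropyl}phenol | COc1cc(OCc2ccccc2)ccc1CC[C@H](c1ccc(OCc2ccccc2)cc1)c1cc(CC[C@H](O)c2cc(OCc3ccccc3)ccc2OC)ccc1O
A7 | alternative 3 | 2-[(1R)-3-[4-(benzyloxy)-2-methoxyphenyl]-1-[4-(benzyloxy)phenyl]propyl]-4-{(3S)-3-[5-(benzyloxy)-2-methoxyphenyl]-3-hydroxypropyl}-4-methoxycyclohexa-2,5-dien-1-one, both C4 epimers | COc1cc(OCc2ccccc2)ccc1CC[C@H](c1ccc(OCc2ccccc2)cc1)C1=CC(OC)(CC[C@H](O)c2cc(OCc3ccccc3)ccc2OC)C=CC1=O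
A8 | alternative 3 | (2S)-2-[5-(benzyloxy)-2-methoxyphenyl]-6-[(1R)-3-[4-(benzyloxy)-2-methoxyphenyl]-1-[4-(benzyloxy)phenyl]propyl]chroman-7-ol | COc1cc(OCc2ccccc2)ccc1CC[C@H](c1ccc(OCc2ccccc2)cc1)c1cc2c(cc1O)O[C@H](c1cc(OCc3ccccc3)ccc1OC)CC2
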